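The route rests on disconnecting the C1–C6 bond of the cyclohexanone ring (C1 carries the ester, C6 the side chain). In one operation the methyl ketone enolate of the open-chain bis-epoxide 15 opens the C6–C7 oxirane at C6, which closes the carbocycle. The C7 alkoxide released then displaces the chloride on C14, so the oxirane migrates into its final exocyclic position. The step exploits two features. Ring carbon C6 adjoins the quaternary oxirane carbon C7, and the C2 carbonyl is blocked on its other side by the quaternary carbon C3 of the fused oxirane. No ring is closed afterwards. The precursor is an acyclic skipped bis(epoxy ketone) bearing a chloromethyl group.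

Key step: step 8

Atom labels used in the text only:
- C1 = ring CH bearing the ester
- C2 = ring C=O
- C3 = ring oxirane carbon bearing CH3
- C4 = ring oxirane CH
- C5 = ring CH2
- C6 = ring CH bearing the side chain
- C7 = quaternary carbon of the exocyclic oxirane, and C14 = its CH2
- C8 = side-chain C=O
- C9=C10 = E-alkene
- C11 = carbon bearing OOH and two CH3

Assumption: the target is taken as drawn, that is (1S,3S,4R,6S) in 7-oxabicyclo[4.1.0]heptane numbering and (2R) in the exocyclic oxirane. The C8 carbinol of 14 is carried as a mixture of epimers because step 7 removes that centre.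

Step 1
Reactants: 1 1,3-dichloropropan-2-one; 2 vinylmagnesium bromide
Product: 4 2-(chloromethyl)-2-ethenyloxirane (racemic), via bromomagnesium alkoxide 3 (not isolated)
Conditions: THF, −78 to 0 °C; then aq NaOH, Et2O, rt
Reagents that add atoms: none
Why: Grignard 1,2-addition to the ketone followed by Williamson-type 3-exo-tet closure of the chlorohydrin alkoxide; 4 is racemic, which does not matter because its stereocentre becomes sp2 in step 2.

Step 2
Reactants: 5 (S)-but-3-yn-2-ol; 4 2-(chloromethyl)-2-ethenyloxirane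
Product: 7 (2Z,5Z,7S)-2-(chloromethyl)-6-methylocta-2,5-diene-1,7-diol, via alkenylmagnesium chelate 6 (not isolated)
Conditions: 5, MeMgBr (2.2 equiv), CuI (10 mol %), Et2O, −10 °C to rt; then 4 (excess), −40 to 0 °C; aqueous work-up
Reagents that add atoms: methylmagnesium bromide, C[Mg]Br
Why: Copper-catalysed anti-carbomagnesiation of the propargylic alkoxide delivers CH3 to C3 and magnesium to C4 inside a five-membered chelate, which fixes the Z-alkene (C2 cis to C5), and the alkenylcopper species then opens vinyloxirane 4 in the SN2' sense at its terminal CH2, where the oxirane CH2O arm should take the outside position (as isoprene monoxide does) so that CH2Cl ends cis to C5; the carbinol stereocentre is that of 5.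

Step 3
Reactants: 7 (2Z,5Z,7S)-2-(chloromethyl)-6-methylocta-2,5-diene-1,7-diol
Product: 8 (2S,3Z)-5-[(2R,3R)-3-(chloromethyl)-3-(hydroxymethyl)oxiran-2-yl]-3-methylpent-3-en-2-ol
Conditions: Ti(OiPr)4, D-(−)-diethyl tartrate, t-BuOOH, 4 Å MS, CH2Cl2, −20 °C
Reagents that add atoms: tert-butyl hydroperoxide, CC(C)(C)OO
Why: Sharpless asymmetric epoxidation: the primary E-type allylic alcohol at C8 is a fast substrate and D-(−)-tartrate delivers oxygen to the face that makes C6 and C7 both R, while the secondary, Z-substituted (S)-allylic alcohol at C2 is the slow-reacting partner of this tartrate and should remain.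

Step 4
Reactants: 8 (2S,3Z)-5-[(2R,3R)-3-(chloromethyl)-3-(hydroxymethyl)oxiran-2-yl]-3-methylpent-3-en-2-ol
Product: 9 (1S)-1-[(2R,3S)-3-{[(2R,3R)-3-(chloromethyl)-3-(hydroxymethyl)oxiran-2-yl]methyl}-2-methyloxiran-2-yl]ethan-1-ol
Conditions: mCPBA, CH2Cl2, 0 °C
Reagents that add atoms: 3-chloroperoxybenzoic acid, OOC(=O)c1cccc(Cl)c1
Why: Hydroxyl-directed peracid epoxidation: A(1,3) strain against the cis substituent C5 holds the carbinol hydrogen in the alkene plane, so the hydrogen-bonded peracid attacks the face that carries the (S)-hydroxyl group and should give the threo epoxy alcohol with (R)-C3 and (S)-C4.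

Step 5
Reactants: 9 bis-epoxy diol
Product: 10 (2S,3R)-3-{[(2S,3S)-3-acetyl-3-methyloxiran-2-yl]methyl}-2-(chloromethyl)oxirane-2-carbaldehyde
Conditions: Dess–Martin periodinane (2.5 equiv), CH2Cl2, 0 °C to rt
Reagents that add atoms: none
Why: Dess–Martin oxidation of both alcohols at once under mild, non-basic conditions that leave the oxiranes and the alkyl chloride alone; the auxiliary stereocentre C2 is erased after it has set C3 and C4 (C3 becomes S, and C7 becomes S, by a change of priorities only).

Step 6
Reactants: 10 keto aldehyde; 11 2-methylbut-1-en-3-yne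
Product: 14 (2E)-1-[(2R,3R)-3-{[(2S,3S)-3-acetyl-3-methyloxiran-2-yl]methyl}-2-(chloromethyl)oxiran-2-yl]-4-methylpenta-2,4-dien-1-ol (both carbinol epimers), via dienylzirconocene chloride 12 (not isolated), via dienyl(methyl)zinc 13 (not isolated)
Conditions: 11, Cp2Zr(H)Cl, CH2Cl2, rt; Me2Zn, toluene, −65 °C; then 10, 0 °C; aqueous work-up
Reagents that add atoms: none
Why: Hydrozirconation of the alkyne of 11 (syn and terminal, hence E), zirconium-to-zinc transmetalation and 1,2-addition of the alkenylzinc, a reagent that adds to aldehydes but not to the hindered methyl ketone; the new carbinol centre C8 forms as a mixture that step 7 removes.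

Step 7
Reactants: 14 dienyl carbinol
Product: 15 (2E)-1-[(2S,3R)-3-{[(2S,3S)-3-acetyl-3-methyloxiran-2-yl]methyl}-2-(chloromethyl)oxiran-2-yl]-4-methylpenta-2,4-dien-1-one
Conditions: Dess–Martin periodinane, CH2Cl2, 0 °C
Reagents that add atoms: none
Why: Dess–Martin oxidation of the allylic alcohol gives the dienone, whose carbonyl group has no α-hydrogen on either side, so that the methyl ketone is the only enolisable site in step 8.

Step 8
Reactants: 15 open-chain bis(epoxy ketone)
Product: 18 (1S,4R,6S)-1-methyl-4-{(2R)-2-[(2E)-4-methylpenta-2,4-dienoyl]oxiran-2-yl}-7-oxabicyclo[4.1.0]heptan-2-one, via lithium enolate 16 (not isolated), via lithium chlorohydrin alkoxide 17 (not isolated)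
Conditions: LiN(SiMe3)2 (1.05 equiv), THF, 0.005 M, −78 °C to rt
Reagents that add atoms: none
Why: LiN(SiMe3)2 can only remove a proton from the C1 methyl group of 15 (C3 and C7 are quaternary, the dienone has no α-hydrogen); enolate 16 attacks C6 of the trisubstituted oxirane from the side opposite its C6–O bond, and the tertiary alkoxide 17 released on C7 then displaces the neighbouring chloride. The closest known reaction types are the Stork-type intramolecular alkylation of an enolate by an epoxide and the opening and re-closure of epihalohydrins by carbanions (a Payne-like epoxide migration). The carbocycle closes in the 6-(enolendo)-exo-tet mode, helped by the cis-oxirane C3–C4 that holds C2 and C5 on one side like a Z-alkene, and the new oxirane C7–C14 closes 3-exo-tet. C6 is the only stereocentre that is remade, fixed by SN2 inversion of the centre set in step 3, while C7 keeps all four of its bonds and thus its configuration, so both follow from the alkene geometry of 7 and the tartrate. The step needs C- over O-alkylation and 6-exo over 7-endo attack: the lithium ion, chelated by the oxirane oxygen and the C8 carbonyl, should favour attack through carbon and activate the C6–O bond, and C7 is fully substituted. High dilution keeps the enolate away from the dienone of a second molecule, and attack on the other oxirane would need a three- or four-membered ring.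

Step 9
Reactants: 18 bicyclic ketone
Product: 21 (1S,3S,4R,6S)-1-methyl-4-{(2R)-2-[(2E)-4-methylpenta-2,4-dienoyl]oxiran-2-yl}-2-oxo-7-oxabicyclo[4.1.0]heptan-3-yl 3-methylbutanoate, via potassium enolate 19 (not isolated), via potassium alkoxide 20 (not isolated)
Conditions: KN(SiMe3)2, THF, −78 °C; 3-phenyl-2-(phenylsulfonyl)oxaziridine, −78 °C; then (i-BuCO)2O, DMAP (cat.), −78 to 0 °C
Reagents that add atoms: 3-phenyl-2-(phenylsulfonyl)oxaziridine, O=S(=O)(c1ccccc1)N1OC1c1ccccc1; 3-methylbutanoic anhydride, CC(C)CC(=O)OC(=O)CC(C)C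
Why: Davis oxidation of the ketone enolate followed by O-acylation in the same flask: only C1 can enolise, and the oxaziridine approaches the face opposite to both the C6 side chain and the fused oxirane oxygen, which sets (S)-C1 trans to C6, the equatorial and also thermodynamically preferred arrangement.

Step 10
Reactants: 21 dienone ester
Product: 22 (1S,3S,4R,6S)-1-methyl-4-{(2R)-2-[(2E)-4-methyl-4-(triethylsilylperoxy)pent-2-enoyl]oxiran-2-yl}-2-oxo-7-oxabicyclo[4.1.0]heptan-3-yl 3-methylbutanoate
Conditions: Co(thd)2 (cat., thd = 2,2,6,6-tetramethylheptane-3,5-dionate), O2 (1 atm), Et3SiH, 1,2-dichloroethane, rt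
Reagents that add atoms: dioxygen, O=O; triethylsilane, CC[SiH](CC)CC
Why: Mukaiyama–Isayama hydrosilylperoxidation: the cobalt hydride transfers a hydrogen atom to the terminal CH2 of the 1,1-disubstituted alkene, and the tertiary radical, conjugated to the enone, should take up O2 at C11 so that the E-enone is kept, the regiochemistry known for 2,4-dienoates.

Step 11
Reactants: 22 triethylsilyl peroxide
Product: 23 CNP0131119.1, (1S,3S,4R,6S)-4-{(2R)-2-[(2E)-4-hydroperoxy-4-methylpent-2-enoyl]oxiran-2-yl}-1-methyl-2-oxo-7-oxabicyclo[4.1.0]heptan-3-yl 3-methylbutanoate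
Conditions: PPTS (cat.), MeOH, 0 °C
Reagents that add atoms: none
Why: Acid-catalysed methanolysis of the labile Si–O bond of the silyl peroxide; both oxiranes are deactivated towards acid by their neighbouring carbonyl groups and a tertiary hydroperoxide cannot undergo Kornblum–DeLaMare fragmentation.

Compound list
1 | 1,3-dichloropropan-2-one | ClCC(=O)CCl | starting material
2 | vinylmagnesium bromide | C=C[Mg]Br | starting material
3 | bromomagnesium 1-chloro-2-(chloromethyl)but-3-en-2-olate | ClCC(CCl)(C=C)O[Mg]Br | intermediate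
4 | 2-(chloromethyl)-2-ethenyloxirane (racemic) | ClCC1(C=C)CO1 | intermediate
5 | (S)-but-3-yn-2-ol | C[C@H](O)C#C | starting material
6 | bromomagnesium (2S,3Z)-4-(bromomagnesio)-3-methylbut-3-en-2-olate | C[C@H](O[Mg]Br)/C(C)=C\[Mg]Br | intermediate
7 | (2Z,5Z,7S)-2-(chloromethyl)-6-methylocta-2,5-diene-1,7-diol | C[C@H](O)/C(C)=C\C/C=C(\CCl)CO | intermediate
8 | (2S,3Z)-5-[(2R,3R)-3-(chloromethyl)-3-(hydroxymethyl)oxiran-2-yl]-3-methylpent-3-en-2-ol | C[C@H](O)/C(C)=C\C[C@H]1O[C@]1(CCl)CO | intermediate
9 | (1S)-1-[(2R,3S)-3-{[(2R,3R)-3-(chloromethyl)-3-(hydroxymethyl)oxiran-2-yl]methyl}-2-methyloxiran-2-yl]ethan-1-ol | C[C@H](O)[C@@]1(C)O[C@H]1C[C@H]1O[C@]1(CCl)CO | intermediate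
10 | (2S,3R)-3-{[(2S,3S)-3-acetyl-3-methyloxiran-2-yl]methyl}-2-(chloromethyl)oxirane-2-carbaldehyde | CC(=O)[C@@]1(C)O[C@H]1C[C@H]1O[C@]1(CCl)C=O | intermediate
11 | 2-methylbut-1-en-3-yne | C=C(C)C#C | starting material
12 | chlorobis(cyclopentadienyl)[(1E)-3-methylbuta-1,3-dien-1-yl]zirconium | C=C(C)/C=C/[Zr](Cl)(C1C=CC=C1)C1C=CC=C1 | intermediate
13 | methyl[(1E)-3-methylbuta-1,3-dien-1-yl]zinc | C=C(C)/C=C/[Zn]C | intermediate
14 | (2E)-1-[(2R,3R)-3-{[(2S,3S)-3-acetyl-3-methyloxiran-2-yl]methyl}-2-(chloromethyl)oxiran-2-yl]-4-methylpenta-2,4-dien-1-ol, both carbinol epimers | CC(=O)[C@@]1(C)O[C@H]1C[C@H]1O[C@]1(CCl)C(O)/C=C/C(C)=C | intermediate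
15 | (2E)-1-[(2S,3R)-3-{[(2S,3S)-3-acetyl-3-methyloxiran-2-yl]methyl}-2-(chloromethyl)oxiran-2-yl]-4-methylpenta-2,4-dien-1-one | CC(=O)[C@@]1(C)O[C@H]1C[C@H]1O[C@]1(CCl)C(=O)/C=C/C(C)=C | intermediate
16 | lithium enolate of 15 (C1=C2) | [Li]OC(=C)[C@@]1(C)O[C@H]1C[C@H]1O[C@]1(CCl)C(=O)/C=C/C(C)=C | intermediate
17 | ring-closed lithium alkoxide (C7–OLi next to CH2Cl) | C1C(=O)[C@@]2(C)O[C@H]2C[C@H]1[C@@](O[Li])(CCl)C(=O)/C=C/C(C)=C | intermediate
18 | (1S,4R,6S)-1-methyl-4-{(2R)-2-[(2E)-4-methylpenta-2,4-dienoyl]oxiran-2-yl}-7-oxabicyclo[4.1.0]heptan-2-one | C1C(=O)[C@@]2(C)O[C@H]2C[C@H]1[C@]1(C(=O)/C=C/C(C)=C)CO1 | intermediate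
19 | potassium enolate of 18 (C1=C2) | C1=C(O[K])[C@@]2(C)O[C@H]2C[C@H]1[C@]1(C(=O)/C=C/C(C)=C)CO1 | intermediate
20 | potassium alkoxide of the (3S)-3-hydroxy derivative of 18 | [K]O[C@@H]1C(=O)[C@@]2(C)O[C@H]2C[C@H]1[C@]1(C(=O)/C=C/C(C)=C)CO1 | intermediate
21 | (1S,3S,4R,6S)-1-methyl-4-{(2R)-2-[(2E)-4-methylpenta-2,4-dienoyl]oxiran-2-yl}-2-oxo-7-oxabicyclo[4.1.0]heptan-3-yl 3-methylbutanoate | CC(C)CC(=O)O[C@@H]1C(=O)[C@@]2(C)O[C@H]2C[C@H]1[C@]1(C(=O)/C=C/C(C)=C)CO1 | intermediate
22 | triethylsilyl peroxide of the target | CC(C)CC(=O)O[C@@H]1C(=O)[C@@]2(C)O[C@H]2C[C@H]1[C@]1(C(=O)/C=C/C(C)(C)OO[Si](CC)(CC)CC)CO1 | intermediate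
23 | CNP0131119.1 | CC(C)CC(=O)O[C@@H]1C(=O)[C@@]2(C)O[C@H]2C[C@H]1[C@]1(C(=O)/C=C/C(C)(C)OO)CO1 | target

Total step count: 11. Longest linear sequence: 11 steps (1 → 4 → 7 → … → 23).

Steps most likely to fail

Step 8. The enolate may alkylate through oxygen. It may also be lost by conjugate addition to the dienone before the hindered oxirane next to the C8 carbonyl opens. The fallback moves the ring closure ahead of the C8 oxidation; it sets out from 14 and comes back at 18.
- Carbinol 14 is silylated (Et3SiCl, imidazole, CH2Cl2) to the triethylsilyl ether of 14 F1. Its oxirane is no longer flanked by a carbonyl group, and it holds no Michael acceptor.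
- LiN(SiMe3)2 then brings about the same oxirane opening and re-closure to the bicyclic silyl ether F2.
- Methanolysis (PPTS, MeOH) gives the bicyclic dienol F3.
- Dess–Martin oxidation returns to 18.
- The carbocycle is still closed in the last ring-forming operation.

Step 2. Control of the C6=C7 geometry in the SN2' opening may be poor, and the organometallic may attack the allylic chloride of the product further. The fallback builds the alkene by metathesis under thermodynamic control; it sets out from 5 and comes back at 7.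
- Chelate 6 is trapped with allyl bromide to give (2S,3Z)-3-methylhepta-3,6-dien-2-ol F4.
- Cross-metathesis of its terminal alkene with methyl 2-(chloromethyl)acrylate (second-generation Hoveyda–Grubbs catalyst, CH2Cl2, reflux) should give methyl (2Z,5Z,7S)-2-(chloromethyl)-7-hydroxy-6-methylocta-2,5-dienoate F5, in which C5 stands trans to the ester.
- i-Bu2AlH (CH2Cl2, −78 °C) reduces the ester to 7.

Step 9. The potassium enolate of 18 is the enolate of a γ,δ-epoxy ketone. It may be lost by attack on C7 (cyclopropane formation) or by addition to the dienone before it is oxidised. The fallback avoids a free enolate in the oxidation; it sets out from 18 and comes back at 21.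
- LiN(SiMe3)2 in the presence of Me3SiCl (internal quench, THF, −78 °C) gives the trimethylsilyl enol ether of 18 F6.
- F6 is oxidised under neutral conditions with lead tetrakis(3-methylbutanoate), made from Pb(OAc)4 and 3-methylbutanoic acid. This is the known α-acyloxylation of silyl enol ethers by tetravalent lead carboxylates, and it gives 21 directly.

Further compounds
F1 | step 8 | triethylsilyl ether of 14 | CC(=O)[C@@]1(C)O[C@H]1C[C@H]1O[C@]1(CCl)C(O[Si](CC)(CC)CC)/C=C/C(C)=C
F2 | step 8 | bicyclic silyl ether | C1C(=O)[C@@]2(C)O[C@H]2C[C@H]1[C@]1(C(O[Si](CC)(CC)CC)/C=C/C(C)=C)CO1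
F3 | step 8 | bicyclic dienol | C1C(=O)[C@@]2(C)O[C@H]2C[C@H]1[C@]1(C(O)/C=C/C(C)=C)CO1
F4 | step 2 | (2S,3Z)-3-methylhepta-3,6-dien-2-ol | C[C@H](O)/C(C)=C\CC=C
F5 | step 2 | methyl (2Z,5Z,7S)-2-(chloromethyl)-7-hydroxy-6-methylocta-2,5-dienoate | C[C@H](O)/C(C)=C\C/C=C(\CCl)C(=O)OC
F6 | step 9 | trimethylsilyl enol ether of 18 | C1=C(O[Si](C)(C)C)[C@@]2(C)O[C@H]2C[C@H]1[C@]1(C(=O)/C=C/C(C)=C)CO1
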